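**The hunch.** A one-step world has solid substrate falling in proportion to itself, so both charges should show the same fraction at the same time. But at 50.0 min ochre holds 63% and blue 82%, a gap of 19 percentage points against a scatter of 1.5 points.

all flasks: gas 59 mM (held)

| flask | solid substrate | remark | time |
|---|---|---|---|
| ochre | 0.80 M | the very flask that is asked about, followed so far |  |
| blue | 1.6 M | run made earlier |  |
| flask | 0.80 M |  | 2.5 h |

| run | time / min | product / % | solid substrate / % |
|---|---|---|---|
| ochre | 40.0 | 24 | 71 |
| ochre | 50.0 | 30 | 63 |
| blue | 40.0 | 10 | 84 |
| blue | 50.0 | 19 | 82 |
| blue | 60.0 | 21 | 75 |

(standard deviation of a reading: 1.5 percentage points)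

- given per volume of solution although it is solid: solid substrate
- at the start none of the solid substrate is in solution
- at the start none of the gas is in solution

- the best time, 2.5 h at the latest, for product
- the amount of product, in percent of the solid substrate charged, at that time
- the first time at which product reaches 68%, in the same percent

**Clearing time.** Ochre has lost 37.0% of its charge by 50.0 min, so at that average molar pace the charge lasts 2.25 h. This is the clearing time, the charge divided by its molar loss rate, or zero-order depletion time. Blue reads 4.00 h, about twice ochre's value, for twice the charge.

**Own reckoning.** The flask asked about is ochre itself, and at that pace this reckoning clears it before the limit. Ochre's balance, as read, lacks 7.00% at 50.0 min. Taking that as a held pool, this reckoning puts product at 68% at 1.69 h and at 93.0% at clearing, with the pool still to drain, so its best time is the limit, 2.5 h.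

**The forecast.** It gives 2.5 h, 90% and 1.75 h, arguing that “Doubling the charge changes nothing”. Its best lies below this reckoning's clearing value.

**The flask.** It gives 2.50 h, 97.7% and 1.73 h, with solid substrate at 0% and dissolved substrate at 2.30% at 2.50 h.

    solid substrate ⇌ dissolved substrate, rate k1*(cs1 - [dissolved substrate]) while solid is left; crystals form when [dissolved substrate] > cs1 (solubility = 0.0510 M, k = 0.720 min⁻¹)
    dissolved substrate + reagent → product (k = 3.00 L mol⁻¹ min⁻¹)
    gas ⇌ reagent, rate k3*(csat - [reagent]) (kL = 0.300 min⁻¹)

**A heavier charge.** At ochre's molar pace, the neighbour flask charged with 1.4 M reckons a clearing time of 3.94 h, beyond the limit, and so a fall in solid substrate of 63.5% of its charge by 2.50 h. Simulated, that neighbour flask's solid substrate has fallen by 59.7% of its charge at that time, and its product stands at 56.6%.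

The runs are calculated for substances that don't exist; noise was put on by code.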